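**Retrosynthetic overview**
1. The last events are O-debenzylation at C7 and a catalyst-controlled hydrogenation of the C3=C4 bond of an isoflav-3-ene, which sets C3.
2. The pyran ring of that isoflav-3-ene is opened at C2–C3 and C4–C4a in one cationic [4+2] (oxa-Povarov) annulation. The partners are an O-aryl oxocarbenium ion on ring A (O1=C2H2+, from a pivaloyloxymethyl aryl ether) and a ring B β-methoxystyrene (C3=C4–OMe).
3. Enabling feature: C4a of ring A is the only free carbon ortho to O1 (C8 carries OMe) and lies para to the C7 oxygen, so a cation tethered to O1 can close only there. A temporary OMe on C4 makes the aryl-bearing C3 the nucleophilic carbon and leaves as methanol in the same flask.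
4. Ring order: rings A and B come from commercial arenes; the pyran ring is the only ring formed (step 5).

Key step: step 5

Remark: isoflavan numbering is used (O1, C2, C3, C4, C4a, C5–C8, C8a; ring B primed); the stereocenter of the target is C3 with the S configuration (C2 > C1' > C4 > H).

**Step 1**
Reactants: 1 2-methoxybenzene-1,3-diol
Product: 2 3-(benzyloxy)-2-methoxyphenol
Conditions: BnBr (0.9 equiv), K2CO3, acetone, reflux
Reagents that add atoms: benzyl bromide, BrCc1ccccc1
Why: Williamson etherification; the two hydroxyl groups of 1 are equivalent, so a deficit of BnBr should give mainly the monoether, which is separated from recovered 1 and the bis-ether.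

**Step 2**
Reactants: 2 3-(benzyloxy)-2-methoxyphenol
Product: 3 [3-(benzyloxy)-2-methoxyphenoxy]methyl pivalate
Conditions: ClCH2OPiv (1.3 equiv), K2CO3, NaI (cat.), DMF, rt
Reagents that add atoms: chloromethyl pivalate, CC(C)(C)C(=O)OCCl
Why: SN2 O-alkylation of the phenoxide (Williamson type, with Finkelstein activation by iodide), the usual way to aryl pivaloyloxymethyl ethers; the tert-butyl group shields the ester carbonyl from acyl transfer.

**Step 3**
Reactants: 4 1,2,3,4-tetramethoxybenzene
Product: 5 2,3,4,5-tetramethoxybenzaldehyde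
Conditions: Cl2CHOMe (1.2 equiv), TiCl4 (1.5 equiv), CH2Cl2, −10 to 0 °C; then ice water
Reagents that add atoms: dichloromethyl methyl ether, COC(Cl)Cl; water, O
Why: Rieche formylation (Friedel–Crafts type); the two free positions of 4 are equivalent and each is activated by an ortho and a para OMe, and the low temperature should prevent chelation-driven demethylation next to the new CHO.

**Step 4**
Reactants: 5 2,3,4,5-tetramethoxybenzaldehyde
Product: 6 1,2,3,4-tetramethoxy-5-(2-methoxyethenyl)benzene (E/Z mixture)
Conditions: Ph3P(CH2OMe)Cl (1.3 equiv), KOtBu (1.3 equiv), THF, 0 °C to rt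
Reagents that add atoms: (methoxymethyl)triphenylphosphonium chloride, COC[P+](c1ccccc1)(c1ccccc1)c1ccccc1.[Cl-]
Why: Wittig methoxymethylenation of an aryl aldehyde; the E/Z composition does not matter because both alkene carbons become sp2 again in 9.

**Step 5**
Reactants: 3 [3-(benzyloxy)-2-methoxyphenoxy]methyl pivalate; 6 1,2,3,4-tetramethoxy-5-(2-methoxyethenyl)benzene
Product: 9 7-(benzyloxy)-8-methoxy-3-(2,3,4,5-tetramethoxyphenyl)-2H-chromene, via O-aryl oxocarbenium triflate 7 (not isolated), via 4-methoxyisoflavan adduct 8 (not isolated)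
Conditions: TMSOTf (2.2 equiv), 2,6-di-tert-butyl-4-methylpyridine (2.5 equiv), CH2Cl2, −78 °C, slow addition of 3 + 6 (1.2 equiv); then 0 °C to rt; aq. NaHCO3
Reagents that add atoms: none
Why: TMSOTf silylates the pivalate carbonyl of 3 and expels trimethylsilyl pivalate, so ionization can only give the O-aryl oxocarbenium ion 7 (an acyloxy oxygen cannot carry the alternative cation). Enol ether 6 attacks the CH2 of 7 through its aryl-bearing carbon (C2–C3), because the charge then rests on C4 as a methoxycarbenium ion, and C4a of ring A, ortho to O1 and para to the C7 benzyloxy group, closes the pyran ring on that ion by a 6-exo-trig Friedel–Crafts attack (C4–C4a) to give 8. The closest known reaction type is the oxa-Povarov reaction, the formal inverse-demand [4+2] of a cationic aryl 2-oxadiene with an electron-rich alkene. On warming, the second equivalent of TMSOTf ionizes the doubly activated benzylic C4–OMe bond and the hindered pyridine removes H3 (E1), so the temporary C4 oxygen leaves as methanol and the stilbene-like 2H-chromene 9 results. No stereocenter has to be controlled here: C3 and C4 of 8 form as a mixture and are both flattened again, the E/Z mixture of 6 converges, and C3 is set in step 6. The selectivities needed are regiochemical (ring B on C3 and not on C4; closure at C4a) and chemoselective (annulation faster than enol ether oligomerization or intermolecular arene alkylation); they are secured by the oxygen on C4, by the OMe that blocks C8, by the 6-membered intramolecular closure and by slow addition of 3 and 6 to the promoter.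

**Step 6**
Reactants: 9 7-(benzyloxy)-8-methoxy-3-(2,3,4,5-tetramethoxyphenyl)-2H-chromene
Product: 10 (3S)-7-(benzyloxy)-8-methoxy-3-(2,3,4,5-tetramethoxyphenyl)chromane
Conditions: H2 (50 bar), [Ir(cod)((S)-tBu-PHOX)]BArF (1–2 mol%; BArF = B[3,5-(CF3)2C6H3]4), CH2Cl2, rt
Reagents that add atoms: none
Why: Iridium-catalysed asymmetric hydrogenation of a cyclic trisubstituted aryl alkene with a chiral phosphine–oxazoline ligand, a reaction type established for 3-aryl-2H-chromenes; C3 is set by catalyst control of the face to which hydrogen is delivered, the ligand antipode being the one that should give 3S (the sense is to be confirmed on the first run and the (R) ligand used if needed), and the benzyl and methyl ethers are inert.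

**Step 7**
Reactants: 10 (3S)-7-(benzyloxy)-8-methoxy-3-(2,3,4,5-tetramethoxyphenyl)chromane
Product: 11 (3S)-8-methoxy-3-(2,3,4,5-tetramethoxyphenyl)-3,4-dihydro-2H-chromen-7-ol
Conditions: H2 (1 atm), Pd/C (10 wt%), EtOAc–MeOH, rt
Reagents that add atoms: none
Why: Hydrogenolysis of an aryl benzyl ether; the C2–O1 bond is not benzylic and no cation is formed at C4, so C3 should keep its configuration.

**Compound list**
1 | 2-methoxybenzene-1,3-diol | COc1c(O)cccc1O | starting material
2 | 3-(benzyloxy)-2-methoxyphenol | COc1c(O)cccc1OCc1ccccc1 | intermediate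
3 | [3-(benzyloxy)-2-methoxyphenoxy]methyl pivalate | COc1c(OCOC(=O)C(C)(C)C)cccc1OCc1ccccc1 | intermediate
4 | 1,2,3,4-tetramethoxybenzene | COc1ccc(OC)c(OC)c1OC | starting material
5 | 2,3,4,5-tetramethoxybenzaldehyde | COc1cc(C=O)c(OC)c(OC)c1OC | intermediate
6 | 1,2,3,4-tetramethoxy-5-(2-methoxyethenyl)benzene (E/Z mixture) | COC=Cc1cc(OC)c(OC)c(OC)c1OC | intermediate
7 | [3-(benzyloxy)-2-methoxyphenyl](methylidene)oxonium triflate | C=[O+]c1cccc(OCc2ccccc2)c1OC.[O-]S(=O)(=O)C(F)(F)F | intermediate (not isolated)
8 | 7-(benzyloxy)-4,8-dimethoxy-3-(2,3,4,5-tetramethoxyphenyl)chromane (racemic mixture of diastereomers) | COC1c2ccc(OCc3ccccc3)c(OC)c2OCC1c1cc(OC)c(OC)c(OC)c1OC | intermediate (not isolated)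
9 | 7-(benzyloxy)-8-methoxy-3-(2,3,4,5-tetramethoxyphenyl)-2H-chromene | COc1cc(C2=Cc3ccc(OCc4ccccc4)c(OC)c3OC2)c(OC)c(OC)c1OC | intermediate
10 | (3S)-7-(benzyloxy)-8-methoxy-3-(2,3,4,5-tetramethoxyphenyl)chromane | COc1cc([C@H]2COc3c(ccc(OCc4ccccc4)c3OC)C2)c(OC)c(OC)c1OC | intermediate
11 | (3S)-8-methoxy-3-(2,3,4,5-tetramethoxyphenyl)-3,4-dihydro-2H-chromen-7-ol | COc1cc([C@H]2COc3c(ccc(O)c3OC)C2)c(OC)c(OC)c1OC | target

**Totals**
Total step count: 7. Longest linear sequence: 5 steps (1 → 2 → 3 → 9 → 10 → 11; the ring B branch 4 → 5 → 6 joins in step 5).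

**Steps most likely to fail**

Step 5. Cationic oligomerization of the enol ether, or Friedel–Crafts alkylation of the electron-rich rings by the oxocarbenium ion, may outrun the annulation; acid-induced dimerization of the chromene may also occur during the elimination stage. The fallback sets out from 6 and 2 and comes back at 9, building the two bonds one after the other by neutral or anionic chemistry. Hydrolysis of 6 (aq. HCl, THF) should give (2,3,4,5-tetramethoxyphenyl)acetaldehyde F1. Amine-catalysed α-methylenation (aqueous formaldehyde, pyrrolidine, propanoic acid, iPrOH) should give 2-(2,3,4,5-tetramethoxyphenyl)prop-2-enal F2. Base-catalysed oxa-Michael addition of phenol 2 should give 3-[3-(benzyloxy)-2-methoxyphenoxy]-2-(2,3,4,5-tetramethoxyphenyl)propanal F3. Its TsOH-catalysed Friedel–Crafts cyclodehydration (toluene, 60 °C) should close C4–C4a and give 9.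

Step 6. Enantioface discrimination may be poor, or turnover slow, because the ortho-methoxy group twists ring B out of the alkene plane. The fallback sets out from 9 and comes back at 11. Hydroboration–oxidation (BH3·THF; NaOH, H2O2) should give trans-7-(benzyloxy)-8-methoxy-3-(2,3,4,5-tetramethoxyphenyl)chroman-4-ol F4 as the racemate. Dess–Martin oxidation should give 7-(benzyloxy)-8-methoxy-3-(2,3,4,5-tetramethoxyphenyl)chroman-4-one F5, whose C3 epimerizes readily. Asymmetric transfer hydrogenation with dynamic kinetic resolution (RuCl[(S,S)-TsDPEN](p-cymene), HCO2H–Et3N) should give (3S,4S)-7-(benzyloxy)-8-methoxy-3-(2,3,4,5-tetramethoxyphenyl)chroman-4-ol F6. Hydrogenolysis (H2, Pd/C, AcOH–EtOAc) should then remove both the C4 hydroxyl and the benzyl group to give 11.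

Step 2. Acyl transfer from chloromethyl pivalate to the phenoxide may compete with O-alkylation, and the acetal ester may be lost by hydrolysis on isolation. The fallback sets out from 2 and comes back at 7 inside step 5. Alkylation with chloromethyl methyl sulfide (NaH, NaI, DMF) should give 1-(benzyloxy)-2-methoxy-3-[(methylsulfanyl)methoxy]benzene F7. Treatment with SO2Cl2 (CH2Cl2, −78 °C) should give 1-(benzyloxy)-3-(chloromethoxy)-2-methoxybenzene F8. This is used crude in step 5, where AgOTf abstracts chloride in place of the TMSOTf ionization of the pivalate and should give the same ion 7.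

**Further compounds**
F1 | step 5 | (2,3,4,5-tetramethoxyphenyl)acetaldehyde | COc1cc(CC=O)c(OC)c(OC)c1OC
F2 | step 5 | 2-(2,3,4,5-tetramethoxyphenyl)prop-2-enal | COc1cc(C(=C)C=O)c(OC)c(OC)c1OC
F3 | step 5 | 3-[3-(benzyloxy)-2-methoxyphenoxy]-2-(2,3,4,5-tetramethoxyphenyl)propanal (racemic) | COc1cc(C(COc2cccc(OCc3ccccc3)c2OC)C=O)c(OC)c(OC)c1OC
F4 | step 6 | trans-7-(benzyloxy)-8-methoxy-3-(2,3,4,5-tetramethoxyphenyl)chroman-4-ol (racemic; the 3S,4R enantiomer drawn) | COc1cc([C@H]2COc3c(ccc(OCc4ccccc4)c3OC)[C@@H]2O)c(OC)c(OC)c1OC
F5 | step 6 | 7-(benzyloxy)-8-methoxy-3-(2,3,4,5-tetramethoxyphenyl)chroman-4-one (racemic) | COc1cc(C2COc3c(ccc(OCc4ccccc4)c3OC)C2=O)c(OC)c(OC)c1OC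
F6 | step 6 | (3S,4S)-7-(benzyloxy)-8-methoxy-3-(2,3,4,5-tetramethoxyphenyl)chroman-4-ol | COc1cc([C@H]2COc3c(ccc(OCc4ccccc4)c3OC)[C@H]2O)c(OC)c(OC)c1OC
F7 | step 2 | 1-(benzyloxy)-2-methoxy-3-[(methylsulfanyl)methoxy]benzene | COc1c(OCSC)cccc1OCc1ccccc1
F8 | step 2 | 1-(benzyloxy)-3-(chloromethoxy)-2-methoxybenzene | COc1c(OCCl)cccc1OCc1ccccc1
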